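Readings and results were computed on assumed constants; noise was put on by code.

One equivalent of substrate takes up 3 equivalents of reagent on its way to tris adduct, so the first question is how far each charge reaches.

| flask | substrate | reagent | remark | time |
|---|---|---|---|---|
| beta | 0.050 M | 1.2 equiv | run made earlier |  |
| zeta | 0.037 M | 1.2 equiv | run made earlier |  |
| red | 0.074 M | 1.20 equiv |  | 5.0 min |
| blue | 0.074 M | 2.00 equiv |  | 5.0 min |
| grey | 0.074 M | 4.00 equiv |  | 5.0 min |

| run | time / s | tris adduct / % | substrate / % |
|---|---|---|---|
| beta | 12.0 | 0 | 60.1 |
| beta | 40.0 | 0.3 | 28.0 |
| beta | 60.0 | 1.1 | 19.2 |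
| beta | 120 | 4.4 | 8.8 |
| zeta | 12.0 | 0.8 | 66.9 |
| zeta | 40.0 | 0.7 | 35.3 |
| zeta | 60.0 | 1.1 | 24.9 |
| zeta | 120 | 3.1 | 12.5 |

(readings scatter by 0.5 percentage points)

- percentages count the substrate that a species holds: one self-condensation product counts as two
- tris adduct is meant together with its crystals
- solid, in amounts per volume of the solution: crystals
- steps under discussion: crystals <-> tris adduct; 2 substrate -> self-condensation product; substrate + reagent -> single product; reagent + double product -> tris adduct; reagent + single product -> double product

- final tris adduct, as a percentage of the substrate charged, for each flask in turn (red, blue, grey)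

Red has 40.0% of cover, cover being the percentage of the substrate charged that the reagent charge could carry to tris adduct, its equivalents divided by 3. Blue has 66.7% and grey 133%, so the reagent charge falls short of carrying the whole substrate charge to tris adduct in blue and exceeds it in grey.

The next question is how much of the cover 5.0 min can reach. Red and beta share their equivalents, and at fixed equivalents each bimolecular step runs on concentration multiplied by time, while crystals leave the tris adduct count unchanged. Red therefore ends at 3.70 times the concentration-time product of the last beta reading. In beta, tris adduct read 1.1% at 60.0 s and 4.4% at 120 s, so it was still climbing. My reckoning gives ceilings rather than point values: tris adduct does not pass 40.0% in red or 66.7% in blue.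

The forecast gives 9%, 35% and 88%, holding for grey that "excess reagent drives it nearly to completion".

The flasks give 14.5%, 42.2% and 87.0%, so red stands 5.5 percentage points above the forecast.

    crystals ⇌ tris adduct, rate k1*(cs1 - [tris adduct]) while solid is left; crystals form when [tris adduct] > cs1 (solubility = 6.70 mM, k = 2.60 s⁻¹)
    2 substrate → self-condensation product (k = 0.230 M⁻¹ s⁻¹)
    substrate + reagent → single product (k = 0.460 M⁻¹ s⁻¹)
    reagent + double product → tris adduct (k = 0.200 M⁻¹ s⁻¹)
    reagent + single product → double product (k = 0.150 M⁻¹ s⁻¹)

In red, self-condensation ran while substrate was there, with 99.0% of its turnover up to the asked time behind it by 2.50 min, when substrate stood at 3.78%; at 5.00 min tris adduct stood at 14.5%, below the cover of 40.0%, with 5.84% of the reagent charge left. In blue, tris adduct went from 42.2% at 5.00 min to 53.8% at 50.0 min, as reagent fell to 0% of its charge, still below the cover of 66.7%.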